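**Strategy.** Isochromene numbering of the target is used throughout. The route rests on reading the tertiary α-ketol C8(=O)–C7(OH)(CH3) of the carbocyclic ring (C4a–C5–C6–C7–C8–C8a), flanked by the C6 ketone, as an acyloin. A monocyclic 4-ylidene-4H-pyran is assembled that carries a formyl group (C8) on C8a and a 2,3-dioxobutylidene chain (C5, C6, C7 and the methyl group) on C4a. An intramolecular crossed aldehyde–ketone benzoin reaction under a chiral triazolylidene catalyst then closes the carbocycle between C7 and C8, sets the C7 carbinol centre and delivers the bicyclic 6H-isochromene-6,8(7H)-dione at its final oxidation level in one operation. Orsellinoylation of the new hydroxyl and desilylation follow.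

Key step: step 7

Assumption: C7 of the target is (S) (CIP order O > C8 > C6 > CH3), which requires attack of C8 on the Re face of the C7 carbonyl. Both enantiomers of the triazolium precatalyst are commercial; the (5aS,10bR) enantiomer is written on the usual shielding model, and its antipode would be taken if the sense of induction in this new substrate is the opposite.

Assumption: the exocyclic C4a=C5 bond of 14 and 15 is a polarised push–pull double bond of low configurational stability; the SMILES show the isomer that can cyclise.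

Step 1
Reactants: 1 3,3-dimethoxybutan-2-one
Product: 3 3,3-dimethoxybut-1-yne, via enol phosphate 2 (not isolated)
Conditions: LiN(iPr)2 (1.1 equiv), THF, −78 °C; ClP(O)(OEt)2, −78 °C to rt; then LiN(iPr)2 (2.3 equiv), THF, −78 °C to rt; H2O
Reagents that add atoms: none
Why: Conversion of a methyl ketone into a terminal alkyne by elimination of its kinetic enol phosphate with excess amide base; the ketal carbon has no α-hydrogen, so only the methyl group can be enolised.

Step 2
Reactants: 4 2,2,6-trimethyl-4H-1,3-dioxin-4-one; 5 (tert-butyldimethylsilyloxy)acetaldehyde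
Product: 6 6-[3-(tert-butyldimethylsilyloxy)-2-hydroxypropyl]-2,2-dimethyl-4H-1,3-dioxin-4-one (racemic)
Conditions: LiN(iPr)2, THF, −78 °C; then 5, −78 °C; aq. NH4Cl
Reagents that add atoms: none
Why: Vinylogous aldol addition of the lithium dienolate of the dioxinone, which reacts with aldehydes at the γ-carbon (the C6 methyl group); the racemic carbinol centre is removed in step 3.

Step 3
Reactants: 6 6-[3-(tert-butyldimethylsilyloxy)-2-hydroxypropyl]-2,2-dimethyl-4H-1,3-dioxin-4-one
Product: 8 6-[(E)-3-(tert-butyldimethylsilyloxy)prop-1-en-1-yl]-2,2-dimethyl-4H-1,3-dioxin-4-one, via mesylate 7 (not isolated)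
Conditions: MsCl, Et3N, CH2Cl2, 0 °C; then DBU, rt
Reagents that add atoms: none
Why: Mesylation followed by E1cB elimination through the vinylogous dioxinone enolate should give the conjugated (E)-alkene as the thermodynamically preferred isomer.

Step 4
Reactants: 8 6-[(E)-3-(tert-butyldimethylsilyloxy)prop-1-en-1-yl]-2,2-dimethyl-4H-1,3-dioxin-4-one; 9 1,3,3-trimethoxyprop-1-ene
Product: 12 6-[(E)-3-(tert-butyldimethylsilyloxy)prop-1-en-1-yl]-3-(dimethoxymethyl)-4H-pyran-4-one, via acylketene 10 (not isolated), via dihydropyranone 11 (not isolated)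
Conditions: 9 (4 equiv), toluene, 110 °C, slow addition of 8; then pyridinium p-toluenesulfonate (cat.), 80 °C
Reagents that add atoms: none
Why: Retro-[4+2] loss of acetone gives the acylketene, which should undergo inverse-demand hetero-Diels–Alder reaction with the enol ether (ketene carbon to the nucleophilic β-carbon, acyl oxygen to the methoxy-bearing carbon), and acid-catalysed loss of methanol then aromatises the adduct to the 4-pyranone.

Step 5
Reactants: 12 6-[(E)-3-(tert-butyldimethylsilyloxy)prop-1-en-1-yl]-3-(dimethoxymethyl)-4H-pyran-4-one; 3 3,3-dimethoxybut-1-yne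
Product: 14 4-(2,3-dioxobutylidene)-6-[(E)-3-hydroxyprop-1-en-1-yl]-4H-pyran-3-carbaldehyde, via propargylic alcohol 13 (not isolated)
Conditions: 3 (1.3 equiv), n-BuLi (1.25 equiv), THF, −78 °C; then 12, −78 to −20 °C; then 2 M HCl (aq), THF, rt
Reagents that add atoms: water, O
Why: 1,2-Addition of the hard lithium acetylide to the pyranone carbonyl followed by Meyer–Schuster rearrangement through the 4-alkynylpyrylium ion should give the push–pull 4-(2-oxoalkylidene)pyran, and the same aqueous acid hydrolyses the vinylogous acetal at C8, the ketal at C7 and the primary silyl ether.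

Step 6
Reactants: 14 4-(2,3-dioxobutylidene)-6-[(E)-3-hydroxyprop-1-en-1-yl]-4H-pyran-3-carbaldehyde
Product: 15 (E)-3-[4-(2,3-dioxobutylidene)-5-formyl-4H-pyran-2-yl]prop-2-en-1-yl acetate
Conditions: Ac2O, pyridine, CH2Cl2, 0 °C to rt
Reagents that add atoms: acetic anhydride, CC(=O)OC(C)=O
Why: Standard acetylation of the only hydroxyl group, a primary allylic alcohol.

Step 7
Reactants: 15 (E)-3-[4-(2,3-dioxobutylidene)-5-formyl-4H-pyran-2-yl]prop-2-en-1-yl acetate
Product: 16 (E)-3-[(7S)-7-hydroxy-7-methyl-6,8-dioxo-7,8-dihydro-6H-isochromen-3-yl]prop-2-en-1-yl acetate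
Conditions: (5aS,10bR)-2-(pentafluorophenyl)-5a,10b-dihydro-4H,6H-indeno[2,1-b][1,2,4]triazolo[4,3-d][1,4]oxazin-2-ium tetrafluoroborate (15 mol %), Et3N (15 mol %), toluene, rt to 40 °C, argon
Reagents that add atoms: none
Why: The free triazolylidene adds to the C8 formyl group, proton transfer gives the hydroxy-enamine acyl-anion equivalent, its C8 attacks the C7 ketone, and proton transfer with release of the carbene gives the α-ketol. The closest known reaction type is the enantioselective intramolecular crossed aldehyde–ketone benzoin cyclisation catalysed by aminoindanol-derived triazolium salts, which forms six-membered α-hydroxy ketones with a tertiary carbinol. The carbocycle (C4a–C5–C6–C7–C8–C8a) closes in the 6-exo-trig mode. The new stereocentre C7 is controlled by the catalyst, whose indane unit shields one face of the acyl-anion equivalent so that the C7 carbonyl is attacked on its Re face to give the (S)-carbinol. The step needs site selectivity for C7 over C6 and acyl-anion reactivity at C8 over homoenolate reactivity at C1: C6 is a deactivated vinylogous ester carbonyl conjugated with O1 and would need a 5-exo closure, C7 is an acetyl carbonyl activated by the adjacent C6 carbonyl, C1 carries the ring oxygen and is mismatched as a nucleophile, and the N-pentafluorophenyl triazolium is the catalyst type that favours acyl-anion chemistry. The substrate has no enolisable hydrogen between the reacting carbonyl groups, and the polarised C4a=C5 bond should let the two geometrical isomers interconvert faster than ring closure.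

Step 8
Reactants: 17 orsellinic acid
Product: 18 tert-butyldimethylsilyl 2,4-bis(tert-butyldimethylsilyloxy)-6-methylbenzoate
Conditions: TBSCl (3.5 equiv), imidazole, HCONMe2, rt
Reagents that add atoms: tert-butyldimethylsilyl chloride, CC(C)(C)[Si](C)(C)Cl
Why: Exhaustive silylation of both phenols and the carboxylic acid under standard imidazole-promoted conditions.

Step 9
Reactants: 18 tert-butyldimethylsilyl 2,4-bis(tert-butyldimethylsilyloxy)-6-methylbenzoate
Product: 19 2,4-bis(tert-butyldimethylsilyloxy)-6-methylbenzoyl chloride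
Conditions: (COCl)2, HCONMe2 (cat.), CH2Cl2, 0 °C to rt
Reagents that add atoms: oxalyl chloride, O=C(Cl)C(=O)Cl
Why: Silyl esters are converted directly into acid chlorides by the chloroiminium species under neutral conditions with loss of the silyl chloride, so the aryl silyl ethers should be untouched.

Step 10
Reactants: 16 (E)-3-[(7S)-7-hydroxy-7-methyl-6,8-dioxo-7,8-dihydro-6H-isochromen-3-yl]prop-2-en-1-yl acetate; 19 2,4-bis(tert-butyldimethylsilyloxy)-6-methylbenzoyl chloride
Product: 20 (7S)-3-[(E)-3-acetoxyprop-1-en-1-yl]-7-methyl-6,8-dioxo-7,8-dihydro-6H-isochromen-7-yl 2,4-bis(tert-butyldimethylsilyloxy)-6-methylbenzoate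
Conditions: Et3N, 4-(dimethylamino)pyridine, CH2Cl2, 0 °C to rt
Reagents that add atoms: none
Why: Nucleophile-catalysed acylation of the tertiary α-ketol hydroxyl with the acid chloride; C7 bears no hydrogen, so its configuration cannot be affected.

Step 11
Reactants: 20 (7S)-3-[(E)-3-acetoxyprop-1-en-1-yl]-7-methyl-6,8-dioxo-7,8-dihydro-6H-isochromen-7-yl 2,4-bis(tert-butyldimethylsilyloxy)-6-methylbenzoate
Product: 21 (7S)-3-[(E)-3-acetoxyprop-1-en-1-yl]-7-methyl-6,8-dioxo-7,8-dihydro-6H-isochromen-7-yl 2,4-dihydroxy-6-methylbenzoate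
Conditions: HF·pyridine, pyridine, THF, 0 °C to rt
Reagents that add atoms: none
Why: Buffered fluoride should cleave the two aryl silyl ethers without touching the allylic acetate, the tertiary benzoate or the nucleophile-sensitive pyran ring.

**Compound list**

1 | 3,3-dimethoxybutan-2-one | CC(=O)C(C)(OC)OC | starting material
2 | diethyl 3,3-dimethoxybut-1-en-2-yl phosphate (enol phosphate, not isolated) | C=C(OP(=O)(OCC)OCC)C(C)(OC)OC | intermediate
3 | 3,3-dimethoxybut-1-yne | C#CC(C)(OC)OC | intermediate
4 | 2,2,6-trimethyl-4H-1,3-dioxin-4-one | CC1=CC(=O)OC(C)(C)O1 | starting material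
5 | (tert-butyldimethylsilyloxy)acetaldehyde | O=CCO[Si](C)(C)C(C)(C)C | starting material
6 | 6-[3-(tert-butyldimethylsilyloxy)-2-hydroxypropyl]-2,2-dimethyl-4H-1,3-dioxin-4-one (racemic) | CC1(C)OC(CC(O)CO[Si](C)(C)C(C)(C)C)=CC(=O)O1 | intermediate
7 | 1-(tert-butyldimethylsilyloxy)-3-(2,2-dimethyl-4-oxo-4H-1,3-dioxin-6-yl)propan-2-yl methanesulfonate (mesylate, racemic, not isolated) | CC1(C)OC(CC(OS(C)(=O)=O)CO[Si](C)(C)C(C)(C)C)=CC(=O)O1 | intermediate
8 | 6-[(E)-3-(tert-butyldimethylsilyloxy)prop-1-en-1-yl]-2,2-dimethyl-4H-1,3-dioxin-4-one | CC1(C)OC(/C=C/CO[Si](C)(C)C(C)(C)C)=CC(=O)O1 | intermediate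
9 | 1,3,3-trimethoxyprop-1-ene (E/Z mixture as supplied) | COC=CC(OC)OC | starting material
10 | (E)-6-(tert-butyldimethylsilyloxy)hexa-1,4-diene-1,3-dione (acylketene, not isolated) | O=C=CC(=O)/C=C/CO[Si](C)(C)C(C)(C)C | intermediate
11 | 6-[(E)-3-(tert-butyldimethylsilyloxy)prop-1-en-1-yl]-3-(dimethoxymethyl)-2-methoxy-2,3-dihydro-4H-pyran-4-one (dihydropyranone, diastereomer mixture, not isolated) | COC1OC(/C=C/CO[Si](C)(C)C(C)(C)C)=CC(=O)C1C(OC)OC | intermediate
12 | 6-[(E)-3-(tert-butyldimethylsilyloxy)prop-1-en-1-yl]-3-(dimethoxymethyl)-4H-pyran-4-one | COC(OC)C1=COC(/C=C/CO[Si](C)(C)C(C)(C)C)=CC1=O | intermediate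
13 | 6-[(E)-3-(tert-butyldimethylsilyloxy)prop-1-en-1-yl]-4-(3,3-dimethoxybut-1-yn-1-yl)-3-(dimethoxymethyl)-4H-pyran-4-ol (propargylic alcohol, racemic, not isolated) | COC(OC)C1=COC(/C=C/CO[Si](C)(C)C(C)(C)C)=CC1(O)C#CC(C)(OC)OC | intermediate
14 | 4-(2,3-dioxobutylidene)-6-[(E)-3-hydroxyprop-1-en-1-yl]-4H-pyran-3-carbaldehyde | OC/C=C/C1=C/C(=C/C(=O)C(C)=O)C(C=O)=CO1 | intermediate
15 | (E)-3-[4-(2,3-dioxobutylidene)-5-formyl-4H-pyran-2-yl]prop-2-en-1-yl acetate | CC(=O)OC/C=C/C1=C/C(=C/C(=O)C(C)=O)C(C=O)=CO1 | intermediate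
16 | (E)-3-[(7S)-7-hydroxy-7-methyl-6,8-dioxo-7,8-dihydro-6H-isochromen-3-yl]prop-2-en-1-yl acetate | CC(=O)OC/C=C/C1=CC2=CC(=O)[C@](C)(O)C(=O)C2=CO1 | intermediate
17 | orsellinic acid (2,4-dihydroxy-6-methylbenzoic acid) | Cc1cc(O)cc(O)c1C(=O)O | starting material
18 | tert-butyldimethylsilyl 2,4-bis(tert-butyldimethylsilyloxy)-6-methylbenzoate | Cc1cc(O[Si](C)(C)C(C)(C)C)cc(O[Si](C)(C)C(C)(C)C)c1C(=O)O[Si](C)(C)C(C)(C)C | intermediate
19 | 2,4-bis(tert-butyldimethylsilyloxy)-6-methylbenzoyl chloride | Cc1cc(O[Si](C)(C)C(C)(C)C)cc(O[Si](C)(C)C(C)(C)C)c1C(Cl)=O | intermediate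
20 | (7S)-3-[(E)-3-acetoxyprop-1-en-1-yl]-7-methyl-6,8-dioxo-7,8-dihydro-6H-isochromen-7-yl 2,4-bis(tert-butyldimethylsilyloxy)-6-methylbenzoate | CC(=O)OC/C=C/C1=CC2=CC(=O)[C@](C)(OC(=O)c3c(C)cc(O[Si](C)(C)C(C)(C)C)cc3O[Si](C)(C)C(C)(C)C)C(=O)C2=CO1 | intermediate
21 | (7S)-3-[(E)-3-acetoxyprop-1-en-1-yl]-7-methyl-6,8-dioxo-7,8-dihydro-6H-isochromen-7-yl 2,4-dihydroxy-6-methylbenzoate (CNP0194405.1) | CC(=O)OC/C=C/C1=CC2=CC(=O)[C@](C)(OC(=O)c3c(C)cc(O)cc3O)C(=O)C2=CO1 | target

**Step count.** Total: 11 steps. Longest linear sequence: 8 steps (steps 2, 3, 4, 5, 6, 7, 10, 11); step 1 and steps 8–9 are side branches.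

**Steps most likely to fail**

Step 7. The flat, fully conjugated substrate may give the catalyst too little to distinguish the two faces of the C7 carbonyl, so that facial selectivity is poor. Fallback: setting out from 15, the same C7–C8 bond is closed without asymmetric induction using an achiral azolium (3-benzyl-5-(2-hydroxyethyl)-4-methylthiazolium chloride, Et3N, toluene). This should give racemic (E)-3-(7-hydroxy-7-methyl-6,8-dioxo-7,8-dihydro-6H-isochromen-3-yl)prop-2-en-1-yl acetate F1. The stereocentre is then secured by resolution instead of catalyst control: preparative chromatography on a chiral stationary phase (amylose tris(3,5-dimethylphenylcarbamate)) gives the (S)-enantiomer, and the route is rejoined at 16.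

Step 5. The acetylide may add in conjugate fashion to the unsubstituted ring position next to oxygen (C1) instead of to the carbonyl, and the pyrylium intermediates may open hydrolytically in aqueous acid before the rearrangement is complete. Fallback: setting out from 12, thionation with 2,4-bis(4-methoxyphenyl)-1,3,2,4-dithiadiphosphetane 2,4-disulfide (toluene, 80 °C) gives 6-[(E)-3-(tert-butyldimethylsilyloxy)prop-1-en-1-yl]-3-(dimethoxymethyl)-4H-pyran-4-thione F2. S-Alkylation with commercial 1-bromobutane-2,3-dione (MeCN, rt) gives 2-[(E)-3-(tert-butyldimethylsilyloxy)prop-1-en-1-yl]-5-(dimethoxymethyl)-4-[(2,3-dioxobutyl)sulfanyl]pyrylium bromide F3, which is not isolated. Eschenmoser sulfide contraction (Et3N, PPh3) then gives 1-{6-[(E)-3-(tert-butyldimethylsilyloxy)prop-1-en-1-yl]-3-(dimethoxymethyl)-4H-pyran-4-ylidene}butane-2,3-dione F4. Brief treatment with dilute aqueous HCl in THF hydrolyses the acetal and the silyl ether, and the route is rejoined at 14.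

Step 4. The functionalised dienyl acylketene may dimerise or oligomerise faster than it is intercepted by the only moderately nucleophilic 1,2-disubstituted enol ether, and the advanced dioxinone 8 cannot be used in excess to compensate. Fallback: setting out from 4, which is cheap and is used in excess with 9 as the limiting component (toluene, 110 °C), the order of events is reversed. Acetylketene F5 is trapped by 9 to give 3-(dimethoxymethyl)-2-methoxy-6-methyl-2,3-dihydro-4H-pyran-4-one F6, and pyridinium p-toluenesulfonate converts this into 3-(dimethoxymethyl)-6-methyl-4H-pyran-4-one F7. Lateral deprotonation of the C6 methyl group (LiN(SiMe3)2, THF, −78 °C) and aldol addition to 5 gives 6-[3-(tert-butyldimethylsilyloxy)-2-hydroxypropyl]-3-(dimethoxymethyl)-4H-pyran-4-one F8. Mesylation (MsCl, Et3N) gives 1-(tert-butyldimethylsilyloxy)-3-[5-(dimethoxymethyl)-4-oxo-4H-pyran-2-yl]propan-2-yl methanesulfonate F9, and elimination with DBU rejoins the route at 12.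

**Further compounds**

F1 | step 7 | racemic (E)-3-(7-hydroxy-7-methyl-6,8-dioxo-7,8-dihydro-6H-isochromen-3-yl)prop-2-en-1-yl acetate | CC(=O)OC/C=C/C1=CC2=CC(=O)C(C)(O)C(=O)C2=CO1
F2 | step 5 | 6-[(E)-3-(tert-butyldimethylsilyloxy)prop-1-en-1-yl]-3-(dimethoxymethyl)-4H-pyran-4-thione | COC(OC)C1=COC(/C=C/CO[Si](C)(C)C(C)(C)C)=CC1=S
F3 | step 5 | 2-[(E)-3-(tert-butyldimethylsilyloxy)prop-1-en-1-yl]-5-(dimethoxymethyl)-4-[(2,3-dioxobutyl)sulfanyl]pyrylium bromide | COC(OC)c1c[o+]c(/C=C/CO[Si](C)(C)C(C)(C)C)cc1SCC(=O)C(C)=O.[Br-]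
F4 | step 5 | 1-{6-[(E)-3-(tert-butyldimethylsilyloxy)prop-1-en-1-yl]-3-(dimethoxymethyl)-4H-pyran-4-ylidene}butane-2,3-dione | COC(OC)C1=COC(/C=C/CO[Si](C)(C)C(C)(C)C)=CC1=CC(=O)C(C)=O
F5 | step 4 | acetylketene (buta-1-ene-1,3-dione) | CC(=O)C=C=O
F6 | step 4 | 3-(dimethoxymethyl)-2-methoxy-6-methyl-2,3-dihydro-4H-pyran-4-one | COC1OC(C)=CC(=O)C1C(OC)OC
F7 | step 4 | 3-(dimethoxymethyl)-6-methyl-4H-pyran-4-one | COC(OC)C1=COC(C)=CC1=O
F8 | step 4 | 6-[3-(tert-butyldimethylsilyloxy)-2-hydroxypropyl]-3-(dimethoxymethyl)-4H-pyran-4-one | COC(OC)C1=COC(CC(O)CO[Si](C)(C)C(C)(C)C)=CC1=O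
F9 | step 4 | 1-(tert-butyldimethylsilyloxy)-3-[5-(dimethoxymethyl)-4-oxo-4H-pyran-2-yl]propan-2-yl methanesulfonate | COC(OC)C1=COC(CC(OS(C)(=O)=O)CO[Si](C)(C)C(C)(C)C)=CC1=O
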